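The route rests on cutting the only ring alkene, C3=C4 (numbering: bridgeheads C1 and C5; ring A is C1–C2–C3=C4–C5–C9; ring B is C1–C9–C5–C6–C7–C8; C10 and C11 are the formyl carbons, C1' the side-chain methine). This alkene lies in the bridge between two quaternary bridgeheads, so an allyl group on C1 and a 2-(silyloxymethyl)vinyl group on C5, both axial on the chair of ring B, can be joined by ring-closing metathesis. That single operation closes ring A, creates the bicycle and puts C10 on the alkene. Its precursor is a cyclohexane that already holds all five stereocentres, the C11 aldehyde and the C9 acetate.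

Key step: step 14

Remarks on the chemistry, valid for all steps:
- C2 and C3 of (R)-citronellal become C6 and C1', and its formyl carbon becomes C5. The side chain is therefore bonded directly to the ring; olefinating citronellal and adding to the enoate would instead leave a methylene between ring and stereocentre.
- On ring B the C1 methyl, the C9 oxygen, C11 and H-6 share one face; the allyl arm (C2), C4 and the side chain share the other.
- The C9 hydroxyl is acetylated before the key step. After it, C11 is taken to the alcohol so that both formyl groups are made together, because a free C10 hydroxyl beside the C11 aldehyde would close to a lactol.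
- Assumption: the catalyst of step 1 overrides the weak bias of C1'. The carbinol mixtures in 5 and 16 are carried on because those centres are destroyed in the next step.

Step 1
Reactants: 1 (R)-citronellal; 2 methyl vinyl ketone
Product: 3 (2S,3R)-3,7-dimethyl-2-(3-oxobutyl)oct-6-enal
Conditions: (S)-2-[methoxy(diphenyl)methyl]pyrrolidine (5 mol %), ethyl 3,4-dihydroxybenzoate (20 mol %), neat, 4 °C
Reagents that add atoms: none
Why: Enamine-mediated Michael addition of an aldehyde to an enone, in which the E-enamine of 1 is attacked on the face away from the diphenyl(methoxy)methyl group of the (S)-catalyst, which should set C6 as S, while C1' is not enolisable and is carried through unchanged.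

Step 2
Reactants: 3 (2S,3R)-3,7-dimethyl-2-(3-oxobutyl)oct-6-enal
Product: 4 (4S)-4-[(2R)-6-methylhept-5-en-2-yl]cyclohex-2-en-1-one
Conditions: LiOH·H2O (0.2 equiv), i-PrOH, rt
Reagents that add atoms: none
Why: Intramolecular aldol condensation (the ring-forming half of a Robinson annulation), in which only the methyl ketone enolate can reach the aldehyde through a six-membered ring and the mild base should dehydrate without epimerising C6.

Step 3
Reactants: 4 (4S)-4-[(2R)-6-methylhept-5-en-2-yl]cyclohex-2-en-1-one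
Product: 5 (4S)-1-methyl-4-[(2R)-6-methylhept-5-en-2-yl]cyclohex-2-en-1-ol (both carbinol epimers)
Conditions: MeLi, Et2O, −78 °C
Reagents that add atoms: methyllithium, C[Li]
Why: 1,2-Addition of an organolithium to the enone carbonyl brings in the future C1 methyl group, and the configuration of the new carbinol does not matter because step 4 erases it.

Step 4
Reactants: 5 (4S)-1-methyl-4-[(2R)-6-methylhept-5-en-2-yl]cyclohex-2-en-1-ol
Product: 6 (6S)-3-methyl-6-[(2R)-6-methylhept-5-en-2-yl]cyclohex-2-en-1-one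
Conditions: pyridinium chlorochromate (C5H5NH)[CrO3Cl], 4 Å molecular sieves, CH2Cl2, rt
Reagents that add atoms: pyridinium chlorochromate, [O-][Cr](=O)(=O)Cl.c1cc[nH+]cc1
Why: Babler–Dauben oxidative 1,3-transposition, in which the chromate ester of the tertiary allylic alcohol undergoes a [3,3] shift and oxidation, moving the oxygen to C5 and the alkene to C9=C1 without touching C6.

Step 5
Reactants: 6 (6S)-3-methyl-6-[(2R)-6-methylhept-5-en-2-yl]cyclohex-2-en-1-one
Product: 7 trimethyl{[(3R,6S)-3-methyl-6-[(2R)-6-methylhept-5-en-2-yl]-3-(prop-2-en-1-yl)cyclohex-1-en-1-yl]oxy}silane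
Conditions: allylMgBr, CuBr·SMe2, LiCl, Me3SiCl, THF, −78 °C
Reagents that add atoms: allylmagnesium bromide, C=CC[Mg]Br; chlorotrimethylsilane, C[Si](C)(C)Cl
Why: Chlorotrimethylsilane-accelerated conjugate addition of an allylcopper reagent to a β,β-disubstituted enone, in which axial attack on the half-chair with the C6 side chain pseudo-equatorial should place the allyl group on C1 cis to that side chain, while silylation fixes the enolate at C5=C9 (a minor C1 epimer should be separable at 10 or 11).

Step 6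
Reactants: 7 trimethyl{[(3R,6S)-3-methyl-6-[(2R)-6-methylhept-5-en-2-yl]-3-(prop-2-en-1-yl)cyclohex-1-en-1-yl]oxy}silane
Product: 9 (3R,6S)-3-methyl-6-[(2R)-6-methylhept-5-en-2-yl]-3-(prop-2-en-1-yl)cyclohex-1-en-1-yl trifluoromethanesulfonate, via lithium enolate 8 (not isolated)
Conditions: MeLi, THF, 0 °C; PhNTf2, −78 °C to rt
Reagents that add atoms: N-phenylbis(trifluoromethanesulfonimide), O=S(=O)(N(c1ccccc1)S(=O)(=O)C(F)(F)F)C(F)(F)F
Why: Methyllithium cleaves the silyl enol ether to the regiodefined lithium enolate, which is O-sulfonylated (enol triflate formation) before it can equilibrate toward C6.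

Step 7
Reactants: 9 (3R,6S)-3-methyl-6-[(2R)-6-methylhept-5-en-2-yl]-3-(prop-2-en-1-yl)cyclohex-1-en-1-yl trifluoromethanesulfonate
Product: 10 [(3R,6S)-3-methyl-6-[(2R)-6-methylhept-5-en-2-yl]-3-(prop-2-en-1-yl)cyclohex-1-en-1-yl]methanol
Conditions: Bu3SnCH2OH, Pd(PPh3)4 (5 mol %), LiCl, 1,4-dioxane, 100 °C
Reagents that add atoms: (tributylstannyl)methanol, OC[Sn](CCCC)(CCCC)CCCC
Why: Stille coupling of an enol triflate with a hydroxymethylstannane installs C11 on C5 and gives the primary allylic alcohol needed to direct the epoxidation.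

Step 8
Reactants: 10 [(3R,6S)-3-methyl-6-[(2R)-6-methylhept-5-en-2-yl]-3-(prop-2-en-1-yl)cyclohex-1-en-1-yl]methanol
Product: 11 [(1R,2S,5R,6R)-5-methyl-2-[(2R)-6-methylhept-5-en-2-yl]-5-(prop-2-en-1-yl)-7-oxabicyclo[4.1.0]heptan-1-yl]methanol (epoxide oxygen cis to the C1 methyl, trans to allyl and side chain)
Conditions: Ti(OiPr)4 (10 mol %), D-(−)-diethyl tartrate (12 mol %), t-BuOOH, 4 Å molecular sieves, CH2Cl2, −20 °C
Reagents that add atoms: tert-butyl hydroperoxide, CC(C)(C)OO
Why: Sharpless asymmetric epoxidation, in which the D-(−)-tartrate complex delivers oxygen to the C5=C9 face anti to the C6 side chain and the C1 allyl group (also the less hindered face), while the two alkenes without an allylic hydroxyl are left alone.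

Step 9
Reactants: 11 [(1R,2S,5R,6R)-5-methyl-2-[(2R)-6-methylhept-5-en-2-yl]-5-(prop-2-en-1-yl)-7-oxabicyclo[4.1.0]heptan-1-yl]methanol
Product: 12 (1S,2S,5R,6R)-5-methyl-2-[(2R)-6-methylhept-5-en-2-yl]-5-(prop-2-en-1-yl)-7-oxabicyclo[4.1.0]heptane-1-carbaldehyde
Conditions: Dess–Martin periodinane, pyridine, CH2Cl2, 0 °C to rt
Reagents that add atoms: none
Why: Dess–Martin oxidation of the primary alcohol gives an α,β-epoxy aldehyde that has no α-hydrogen and so can neither epimerise nor eliminate.

Step 10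
Reactants: 13 2-bromoprop-2-en-1-ol
Product: 14 [(2-bromoprop-2-en-1-yl)oxy](tert-butyl)dimethylsilane
Conditions: TBSCl, imidazole, CH2Cl2, rt
Reagents that add atoms: tert-butyldimethylsilyl chloride, CC(C)(C)[Si](C)(C)Cl
Why: Standard silylation of a primary alcohol, with a silyl group bulky enough to suppress oxygen-to-carbon silyl migration in the alkenyllithium of step 11.

Step 11
Reactants: 12 (1S,2S,5R,6R)-5-methyl-2-[(2R)-6-methylhept-5-en-2-yl]-5-(prop-2-en-1-yl)-7-oxabicyclo[4.1.0]heptane-1-carbaldehyde; 14 [(2-bromoprop-2-en-1-yl)oxy](tert-butyl)dimethylsilane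
Product: 16 2-({[tert-butyl(dimethyl)silyl]oxy}methyl)-1-[(1R,2S,5R,6R)-5-methyl-2-[(2R)-6-methylhept-5-en-2-yl]-5-(prop-2-en-1-yl)-7-oxabicyclo[4.1.0]heptan-1-yl]prop-2-en-1-ol (both C11 epimers), via alkenyllithium 15 (not isolated)
Conditions: 14, t-BuLi (2 equiv), Et2O, −78 °C; then 12, −78 °C
Reagents that add atoms: none
Why: Bromine–lithium exchange followed by 1,2-addition of the alkenyllithium to the aldehyde at −78 °C, where the epoxide is inert; both C11 epimers are usable because C11 becomes a formyl carbon in step 12.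

Step 12
Reactants: 16 2-({[tert-butyl(dimethyl)silyl]oxy}methyl)-1-[(1R,2S,5R,6R)-5-methyl-2-[(2R)-6-methylhept-5-en-2-yl]-5-(prop-2-en-1-yl)-7-oxabicyclo[4.1.0]heptan-1-yl]prop-2-en-1-ol
Product: 19 (1R,2R,3R,6S)-1-(3-{[tert-butyl(dimethyl)silyl]oxy}prop-1-en-2-yl)-2-hydroxy-3-methyl-6-[(2R)-6-methylhept-5-en-2-yl]-3-(prop-2-en-1-yl)cyclohexane-1-carbaldehyde, via trimethylsilyl ether 17 (not isolated), via silyloxy aldehyde 18 (not isolated)
Conditions: Me3SiOTf (1.2 equiv), 2,6-lutidine (1.1 equiv), CH2Cl2, −78 to −40 °C; then AcOH, THF, H2O, rt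
Reagents that add atoms: none
Why: Semipinacol rearrangement of a 2,3-epoxy silyl ether, in which Lewis-acid opening of the epoxide at the fully substituted C5 is accompanied by a stereospecific 1,2-shift of the alkenyl group (a better migrating group than hydride) anti to the breaking C5–O bond, so that C4 enters cis to the side chain and the allyl arm while the C9 oxygen stays cis to the new formyl group.

Step 13
Reactants: 19 (1R,2R,3R,6S)-1-(3-{[tert-butyl(dimethyl)silyl]oxy}prop-1-en-2-yl)-2-hydroxy-3-methyl-6-[(2R)-6-methylhept-5-en-2-yl]-3-(prop-2-en-1-yl)cyclohexane-1-carbaldehyde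
Product: 20 (1R,2R,3R,6S)-2-acetoxy-1-(3-{[tert-butyl(dimethyl)silyl]oxy}prop-1-en-2-yl)-3-methyl-6-[(2R)-6-methylhept-5-en-2-yl]-3-(prop-2-en-1-yl)cyclohexane-1-carbaldehyde
Conditions: Ac2O, DMAP, Et3N, CH2Cl2, rt to 40 °C
Reagents that add atoms: acetic anhydride, CC(=O)OC(C)=O
Why: 4-Dimethylaminopyridine-catalysed acylation of the hindered secondary alcohol, safe because the aldehyde has no α-hydrogen and no alkoxide base is present to trigger retro-aldol cleavage.

Step 14
Reactants: 20 (1R,2R,3R,6S)-2-acetoxy-1-(3-{[tert-butyl(dimethyl)silyl]oxy}prop-1-en-2-yl)-3-methyl-6-[(2R)-6-methylhept-5-en-2-yl]-3-(prop-2-en-1-yl)cyclohexane-1-carbaldehyde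
Product: 21 (1R,5R,8S,9R)-2-({[tert-butyl(dimethyl)silyl]oxy}methyl)-1-formyl-5-methyl-8-[(2R)-6-methylhept-5-en-2-yl]bicyclo[3.3.1]non-2-en-9-yl acetate
Conditions: second-generation Hoveyda–Grubbs catalyst RuCl2(=CH-C6H4-2-OiPr)(H2IMes) (10 mol %), 1,4-benzoquinone (20 mol %), toluene (2 mM), 80 °C
Reagents that add atoms: none
Why: The ruthenium alkylidene loads on the monosubstituted allyl terminus (C3), then undergoes intramolecular [2+2] cycloaddition and cycloreversion with the 1,1-disubstituted alkene on C5, forming the C3=C4 bond and releasing ethylene. This is ring-closing olefin metathesis to a trisubstituted cyclohexene, of the kind known for joining 1,3-diaxial alkenyl groups on a cyclohexane into bicyclo[3.3.1]nonenes. Ring A (C1–C2–C3=C4–C5–C9) is closed as a six-membered ring across the 1,3-related carbons C1 and C5 of ring B, which turns the cyclohexane into the bridged bicycle. No stereocentre is created; all five are already present and none can epimerise under the neutral conditions. The catalyst must engage only the two terminal alkenes: the trisubstituted side-chain alkene is far less reactive and cannot form a small ring with either arm, and the chair of ring B with the side chain equatorial holds the two arms syn-diaxial and close. Benzoquinone suppresses isomerisation of the allyl group and high dilution disfavours dimerisation.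

Step 15
Reactants: 21 (1R,5R,8S,9R)-2-({[tert-butyl(dimethyl)silyl]oxy}methyl)-1-formyl-5-methyl-8-[(2R)-6-methylhept-5-en-2-yl]bicyclo[3.3.1]non-2-en-9-yl acetate
Product: 22 (1S,5R,8S,9R)-2-({[tert-butyl(dimethyl)silyl]oxy}methyl)-1-(hydroxymethyl)-5-methyl-8-[(2R)-6-methylhept-5-en-2-yl]bicyclo[3.3.1]non-2-en-9-yl acetate
Conditions: NaBH4, EtOH/THF, −20 °C; AcOH quench
Reagents that add atoms: none
Why: Chemoselective borohydride reduction of the aldehyde beside the acetate takes C11 to the alcohol level, so that no γ-hydroxy aldehyde (and hence no lactol) arises when C10 is unmasked.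

Step 16
Reactants: 22 (1S,5R,8S,9R)-2-({[tert-butyl(dimethyl)silyl]oxy}methyl)-1-(hydroxymethyl)-5-methyl-8-[(2R)-6-methylhept-5-en-2-yl]bicyclo[3.3.1]non-2-en-9-yl acetate
Product: 23 (1S,5R,8S,9R)-1,2-bis(hydroxymethyl)-5-methyl-8-[(2R)-6-methylhept-5-en-2-yl]bicyclo[3.3.1]non-2-en-9-yl acetate
Conditions: HF·pyridine, pyridine, THF, 0 °C to rt
Reagents that add atoms: none
Why: Fluoride cleavage of the primary allylic silyl ether under buffered, weakly acidic conditions that keep the acetate and disfavour acetyl migration.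

Step 17
Reactants: 23 (1S,5R,8S,9R)-1,2-bis(hydroxymethyl)-5-methyl-8-[(2R)-6-methylhept-5-en-2-yl]bicyclo[3.3.1]non-2-en-9-yl acetate
Product: 24 (1R,5R,8S,9R)-1,2-diformyl-5-methyl-8-[(2R)-6-methylhept-5-en-2-yl]bicyclo[3.3.1]non-2-en-9-yl acetate (CNP0299929.2)
Conditions: (COCl)2, DMSO, CH2Cl2, −78 °C; Et3N, −78 to 0 °C
Reagents that add atoms: none
Why: Twofold Swern oxidation of a 1,4-diol to the ene-dialdehyde, in which both alkoxysulfonium ions are formed before base is added so that no lactol or lactone can arise, and the quaternary C5 excludes epimerisation.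

Compound list
1 | (R)-citronellal, (3R)-3,7-dimethyloct-6-enal | O=CC[C@H](C)CCC=C(C)C | starting material
2 | methyl vinyl ketone, but-3-en-2-one | CC(=O)C=C | starting material
3 | (2S,3R)-3,7-dimethyl-2-(3-oxobutyl)oct-6-enal | O=C[C@@H](CCC(C)=O)[C@H](C)CCC=C(C)C | intermediate
4 | (4S)-4-[(2R)-6-methylhept-5-en-2-yl]cyclohex-2-en-1-one | O=C1C=C[C@H]([C@H](C)CCC=C(C)C)CC1 | intermediate
5 | (4S)-1-methyl-4-[(2R)-6-methylhept-5-en-2-yl]cyclohex-2-en-1-ol, both carbinol epimers | CC1(O)C=C[C@H]([C@H](C)CCC=C(C)C)CC1 | intermediate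
6 | (6S)-3-methyl-6-[(2R)-6-methylhept-5-en-2-yl]cyclohex-2-en-1-one | O=C1C=C(C)CC[C@H]1[C@H](C)CCC=C(C)C | intermediate
7 | trimethyl{[(3R,6S)-3-methyl-6-[(2R)-6-methylhept-5-en-2-yl]-3-(prop-2-en-1-yl)cyclohex-1-en-1-yl]oxy}silane (allyl cis to the side chain) | C=CC[C@]1(C)C=C(O[Si](C)(C)C)[C@H]([C@H](C)CCC=C(C)C)CC1 | intermediate
8 | lithium (3R,6S)-3-methyl-6-[(2R)-6-methylhept-5-en-2-yl]-3-(prop-2-en-1-yl)cyclohex-1-en-1-olate (not isolated) | C=CC[C@]1(C)C=C(O[Li])[C@H]([C@H](C)CCC=C(C)C)CC1 | intermediate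
9 | (3R,6S)-3-methyl-6-[(2R)-6-methylhept-5-en-2-yl]-3-(prop-2-en-1-yl)cyclohex-1-en-1-yl trifluoromethanesulfonate | C=CC[C@]1(C)C=C(OS(=O)(=O)C(F)(F)F)[C@H]([C@H](C)CCC=C(C)C)CC1 | intermediate
10 | [(3R,6S)-3-methyl-6-[(2R)-6-methylhept-5-en-2-yl]-3-(prop-2-en-1-yl)cyclohex-1-en-1-yl]methanol | C=CC[C@]1(C)C=C(CO)[C@H]([C@H](C)CCC=C(C)C)CC1 | intermediate
11 | [(1R,2S,5R,6R)-5-methyl-2-[(2R)-6-methylhept-5-en-2-yl]-5-(prop-2-en-1-yl)-7-oxabicyclo[4.1.0]heptan-1-yl]methanol | C=CC[C@@]1(C)CC[C@@H]([C@H](C)CCC=C(C)C)[C@]2(CO)O[C@H]12 | intermediate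
12 | (1S,2S,5R,6R)-5-methyl-2-[(2R)-6-methylhept-5-en-2-yl]-5-(prop-2-en-1-yl)-7-oxabicyclo[4.1.0]heptane-1-carbaldehyde | C=CC[C@@]1(C)CC[C@@H]([C@H](C)CCC=C(C)C)[C@]2(C=O)O[C@H]12 | intermediate
13 | 2-bromoprop-2-en-1-ol (2-bromoallyl alcohol) | OCC(Br)=C | starting material
14 | [(2-bromoprop-2-en-1-yl)oxy](tert-butyl)dimethylsilane | C=C(Br)CO[Si](C)(C)C(C)(C)C | intermediate
15 | (3-{[tert-butyl(dimethyl)silyl]oxy}prop-1-en-2-yl)lithium (not isolated) | [Li]C(=C)CO[Si](C)(C)C(C)(C)C | intermediate
16 | 2-({[tert-butyl(dimethyl)silyl]oxy}methyl)-1-[(1R,2S,5R,6R)-5-methyl-2-[(2R)-6-methylhept-5-en-2-yl]-5-(prop-2-en-1-yl)-7-oxabicyclo[4.1.0]heptan-1-yl]prop-2-en-1-ol, both C11 epimers | C=CC[C@@]1(C)CC[C@@H]([C@H](C)CCC=C(C)C)[C@]2(C(O)C(=C)CO[Si](C)(C)C(C)(C)C)O[C@H]12 | intermediate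
17 | trimethylsilyl ether of 16 at the C11 oxygen (not isolated) | C=CC[C@@]1(C)CC[C@@H]([C@H](C)CCC=C(C)C)[C@]2(C(O[Si](C)(C)C)C(=C)CO[Si](C)(C)C(C)(C)C)O[C@H]12 | intermediate
18 | (1R,2R,3R,6S)-1-(3-{[tert-butyl(dimethyl)silyl]oxy}prop-1-en-2-yl)-3-methyl-6-[(2R)-6-methylhept-5-en-2-yl]-3-(prop-2-en-1-yl)-2-[(trimethylsilyl)oxy]cyclohexane-1-carbaldehyde (not isolated) | C[Si](C)(C)O[C@@H]1[C@@](C)(CC=C)CC[C@@H]([C@H](C)CCC=C(C)C)[C@@]1(C=O)C(=C)CO[Si](C)(C)C(C)(C)C | intermediate
19 | (1R,2R,3R,6S)-1-(3-{[tert-butyl(dimethyl)silyl]oxy}prop-1-en-2-yl)-2-hydroxy-3-methyl-6-[(2R)-6-methylhept-5-en-2-yl]-3-(prop-2-en-1-yl)cyclohexane-1-carbaldehyde | O[C@@H]1[C@@](C)(CC=C)CC[C@@H]([C@H](C)CCC=C(C)C)[C@@]1(C=O)C(=C)CO[Si](C)(C)C(C)(C)C | intermediate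
20 | (1R,2R,3R,6S)-2-acetoxy-1-(3-{[tert-butyl(dimethyl)silyl]oxy}prop-1-en-2-yl)-3-methyl-6-[(2R)-6-methylhept-5-en-2-yl]-3-(prop-2-en-1-yl)cyclohexane-1-carbaldehyde (metathesis precursor) | CC(=O)O[C@@H]1[C@@](C)(CC=C)CC[C@@H]([C@H](C)CCC=C(C)C)[C@@]1(C=O)C(=C)CO[Si](C)(C)C(C)(C)C | intermediate
21 | (1R,5R,8S,9R)-2-({[tert-butyl(dimethyl)silyl]oxy}methyl)-1-formyl-5-methyl-8-[(2R)-6-methylhept-5-en-2-yl]bicyclo[3.3.1]non-2-en-9-yl acetate (metathesis product) | CC(=O)O[C@@H]1[C@@]2(C)CC=C(CO[Si](C)(C)C(C)(C)C)[C@]1(C=O)[C@H]([C@H](C)CCC=C(C)C)CC2 | intermediate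
22 | (1S,5R,8S,9R)-2-({[tert-butyl(dimethyl)silyl]oxy}methyl)-1-(hydroxymethyl)-5-methyl-8-[(2R)-6-methylhept-5-en-2-yl]bicyclo[3.3.1]non-2-en-9-yl acetate | CC(=O)O[C@@H]1[C@@]2(C)CC=C(CO[Si](C)(C)C(C)(C)C)[C@]1(CO)[C@H]([C@H](C)CCC=C(C)C)CC2 | intermediate
23 | (1S,5R,8S,9R)-1,2-bis(hydroxymethyl)-5-methyl-8-[(2R)-6-methylhept-5-en-2-yl]bicyclo[3.3.1]non-2-en-9-yl acetate | CC(=O)O[C@@H]1[C@@]2(C)CC=C(CO)[C@]1(CO)[C@H]([C@H](C)CCC=C(C)C)CC2 | intermediate
24 | (1R,5R,8S,9R)-1,2-diformyl-5-methyl-8-[(2R)-6-methylhept-5-en-2-yl]bicyclo[3.3.1]non-2-en-9-yl acetate, CNP0299929.2 | CC(=O)O[C@@H]1[C@@]2(C)CC=C(C=O)[C@]1(C=O)[C@H]([C@H](C)CCC=C(C)C)CC2 | target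

Total step count: 17. Longest linear sequence: 16 steps (steps 1–9 and 11–17, from 1); step 10 is a one-step branch.

Steps most likely to fail

Step 14, the ring-closing metathesis. The alkylidene formed on the allyl arm may fail to engage the 1,1-disubstituted alkene that sits on quaternary C5 between the formyl group, the acetate and the branched side chain. Oligomerisation through the allyl termini, or drift of the allyl double bond, would then take over. The fallback reverses the order of ring closure and rearrangement. It sets out from 16, where the same alkene hangs on a secondary carbinol carbon and is much more accessible. Metathesis of 16 with the same ruthenium catalyst closes a seven-membered ring (C1–C2–C3=C4–C11–C5–C9) and should give the bridged epoxy alcohol F1. ZnBr2 in CH2Cl2 then carries out the semipinacol rearrangement as a ring contraction. C4, held anti to the C5–O bond by the ring, shifts from C11 to C5 and C11 is expelled as the formyl group, giving the bicyclic hydroxy aldehyde F2. Acetylation as in step 13 comes back to the route at 21.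

Step 5, the conjugate allylation that creates quaternary C1. Facial selectivity rests on a conformational preference of the C6 side chain and may be modest, and allylcopper reagents can also add to the carbonyl group. The fallback sets out from 6. AllylMgBr in Et2O at −78 °C adds to the carbonyl group to give tertiary alcohols whose epimers can be separated. The epimer with the allyl group cis to the side chain is (1S,6S)-3-methyl-6-[(2R)-6-methylhept-5-en-2-yl]-1-(prop-2-en-1-yl)cyclohex-2-en-1-ol F3. KH with 18-crown-6 in THF then induces an anionic oxy-Cope rearrangement, which passes the allyl group suprafacially from C5 to C1 and leaves the regiodefined potassium enolate F4. Trapping with PhNTf2 comes back to the route at 9.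

Step 15, the start of the end game. In 22 and 23 a free C11 hydroxyl sits 1,3 and cis to the C9 acetate, so the acetyl group may migrate from the hindered secondary oxygen to the primary one during reduction, desilylation or handling. The fallback avoids the diol and sets out from 21. HF·pyridine removes the silyl group, and the hydroxy aldehyde closes to the lactol F5, which stays in equilibrium with its open form. MnO2 in CH2Cl2 oxidises the allylic alcohol of the open form and leads directly to 24.

Further compounds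
F1 | step 14 | bridged epoxy alcohol from metathesis of 16: seven-membered ring C1–C2–C3=C4–C11–C5–C9 on ring B, C5–C9 epoxide kept, hydroxyl on C11 (both epimers), CH2OTBS on C4 | OC1C(CO[Si](C)(C)C(C)(C)C)=CC[C@@]2(C)CC[C@@H]([C@H](C)CCC=C(C)C)[C@@]13O[C@H]23
F2 | step 14 | (1R,5R,8S,9R)-2-({[tert-butyl(dimethyl)silyl]oxy}methyl)-9-hydroxy-5-methyl-8-[(2R)-6-methylhept-5-en-2-yl]bicyclo[3.3.1]non-2-ene-1-carbaldehyde | O[C@@H]1[C@@]2(C)CC=C(CO[Si](C)(C)C(C)(C)C)[C@]1(C=O)[C@H]([C@H](C)CCC=C(C)C)CC2
F3 | step 5 | (1S,6S)-3-methyl-6-[(2R)-6-methylhept-5-en-2-yl]-1-(prop-2-en-1-yl)cyclohex-2-en-1-ol | C=CC[C@@]1(O)C=C(C)CC[C@H]1[C@H](C)CCC=C(C)C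
F4 | step 5 | potassium (3R,6S)-3-methyl-6-[(2R)-6-methylhept-5-en-2-yl]-3-(prop-2-en-1-yl)cyclohex-1-en-1-olate | C=CC[C@]1(C)C=C(O[K])[C@H]([C@H](C)CCC=C(C)C)CC1
F5 | step 15 | lactol of desilylated 21: five-membered cyclic hemiacetal between C11 and the C10 oxygen, both anomers | CC(=O)O[C@@H]1[C@@]2(C)CC=C4COC(O)[C@@]14[C@H]([C@H](C)CCC=C(C)C)CC2
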